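**Retrosynthetic overview**
1. Target ⇐ mono-dehydration of C2-symmetric (3S,3'S)-eschscholtzxanthin ⇐ double CBS reduction of rhodoxanthin.
2. Rhodoxanthin ⇐ acid-triggered double 1,10-dehydration (all double bonds shift into the retro positions) plus ketal removal from a C40 6,6'-diol with a central CH2–CH2 unit ⇐ Red-Al reduction ⇐ double acetylide addition of a C22 diyne to two molecules of ketoisophorone ketal.
3. C22 diyne ⇐ double Wittig of a C6 enynyl ylide (two molecules) with a C10 dial; the dial ⇐ cross-metathesis of hexa-1,5-diene with two molecules of methacrolein.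
4. Ketoisophorone ketal ⇐ γ-oxidation and ketalisation of 2,6,6-trimethylcyclohex-2-enone ⇐ one-step CMe2-insertion ring expansion of 2-methylcyclopent-2-enone (key step).
5. Ring order: both six-membered rings come first, from one ring-expansion batch used twice, before any chain is attached; no ring is formed later.

**Assumptions.** 2-Diazopropane is used as a reagent, made beforehand from acetone hydrazone (Ag2O, Et2O, −78 °C) and kept as a cold ether solution. Carotenoid numbering is used for the C40 compounds (C1 = CMe2, C3 = oxygen-bearing ring carbon, C5 = ring C-methyl alkene carbon, C6 = ring carbon carrying the chain, chain C7–C15 and primed). Compounds 11, 13 and 14 are E/Z mixtures at the two Wittig-formed bonds and are drawn all-E; 13 and 14 are mixtures at the tertiary carbinol carbons. Where a step builds two molecules of the same compound into its product, the second molecule is entered under "Reagents that add atoms".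

Step 1
Reactants: 1 2-methylcyclopent-2-en-1-one
Product: 2 2,6,6-trimethylcyclohex-2-en-1-one
Conditions: 2-diazopropane (1.3 equiv, cold Et2O solution, slow addition), Sc(OTf)3 (5 mol %), toluene–CH2Cl2, −78 °C
Reagents that add atoms: 2-diazopropane, CC(C)=[N+]=[N-]
Why: Proposed new method: Sc(OTf)3 activates the enone carbonyl for 1,2-attack by the nucleophilic diazo carbon at −78 °C (the α-methyl group and the low temperature are meant to hold back the competing dipolar addition to the C=C bond), and in the β-diazonio alkoxide the sp3 C5 methylene shifts to the carbon losing N2 in preference to the sp2 C2 because this keeps the enone conjugated, so CMe2 is inserted between C1 and C5 and the hindered product does not react again; the closest known reaction type is the Lewis-acid-catalysed diazoalkane–ketone homologation (Tiffeneau–Demjanov-type ring expansion), established for saturated cycloalkanones and mono- or aryl-substituted diazoalkanes but not for 2-diazopropane on a cyclopentenone.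

Step 2
Reactants: 2 2,6,6-trimethylcyclohex-2-en-1-one
Product: 3 2,6,6-trimethylcyclohex-2-ene-1,4-dione (ketoisophorone)
Conditions: Rh2(cap)4 (cap = caprolactamate, 1 mol %), t-BuOOH (70% aq., 5 equiv), K2CO3 (0.5 equiv), CH2Cl2, 25 °C
Reagents that add atoms: tert-butyl hydroperoxide, CC(C)(C)OO
Why: Dirhodium-catalysed allylic C–H oxidation, in which the tert-butylperoxyl radical abstracts hydrogen from the only allylic ring CH2 (C4, γ to the carbonyl) and the mixed peroxide collapses to the ene-dione, the vinylic methyl group being much less reactive.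

Step 3
Reactants: 3 2,6,6-trimethylcyclohex-2-ene-1,4-dione
Product: 4 7,9,9-trimethyl-1,4-dioxaspiro[4.5]dec-6-en-8-one (ketoisophorone 4-ethylene ketal)
Conditions: ethylene glycol (1.2 equiv), pTsOH·H2O (2 mol %), benzene, reflux, Dean–Stark
Reagents that add atoms: ethylene glycol, OCCO
Why: Acid-catalysed ketalisation goes only at the unhindered C4 carbonyl because the C1 carbonyl is flanked by CMe2 and the methyl-bearing alkene carbon, and the alkene stays conjugated to C1=O so it does not shift.

Step 4
Reactants: 5 hexa-1,5-diene, 6 methacrolein (2-methylprop-2-enal)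
Product: 7 (2E,6E)-2,7-dimethylocta-2,6-dienedial
Conditions: second-generation Hoveyda–Grubbs catalyst RuCl2(SIMes)(=CH–C6H4-2-OiPr) (3 mol %), methacrolein (6 equiv; two molecules are incorporated, one at each alkene of 5), CH2Cl2, 40 °C
Reagents that add atoms: methacrolein (second equivalent), CC(=C)C=O
Why: Double olefin cross-metathesis, in which each terminal alkene of 5 couples with one molecule of the electron-poor 1,1-disubstituted partner used in excess, two molecules of ethene are lost, any self-metathesis oligomer of 5 is cut back to the same dial, and the trisubstituted enal forms E (a geometry that is erased later anyway).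

Step 5
Reactants: 8 (2E)-3-methylpent-2-en-4-yn-1-ol
Product: 9 [(2E)-3-methylpent-2-en-4-yn-1-yl]triphenylphosphonium bromide
Conditions: Ph3P·HBr (1.0 equiv), CH2Cl2, 25 °C
Reagents that add atoms: triphenylphosphine hydrobromide, Br.c1ccc(cc1)P(c1ccccc1)c1ccccc1
Why: Acid-promoted SN1-type substitution of the allylic alcohol, with PPh3 attacking the primary end of the allyl cation, gives the allylic phosphonium salt directly (standard Wittig-salt formation of polyene chemistry).

Step 6
Reactants: 9 [(2E)-3-methylpent-2-en-4-yn-1-yl]triphenylphosphonium bromide, 7 (2E,6E)-2,7-dimethylocta-2,6-dienedial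
Product: 11 (3E,5E,7E,11E,13E,15E)-3,7,12,16-tetramethyloctadeca-3,5,7,11,13,15-hexaene-1,17-diyne, via enynyl phosphorus ylide 10 (not isolated)
Conditions: 9 (2.2 equiv; two molecules are incorporated, one at each aldehyde of 7), NaOMe (2.2 equiv), MeOH–CH2Cl2, 0 → 25 °C
Reagents that add atoms: phosphonium salt 9 (second equivalent), C#C/C(C)=C/C[P+](c1ccccc1)(c1ccccc1)c1ccccc1.[Br-]
Why: Double Wittig olefination, in which NaOMe deprotonates the phosphonium salt (far more acidic than the alkyne C–H) and the semistabilised ylide condenses with both enal groups, the E/Z mixture at the two new C=C bonds being harmless because these bonds become single bonds in step 9.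

Step 7
Reactants: 11 (3E,5E,7E,11E,13E,15E)-3,7,12,16-tetramethyloctadeca-3,5,7,11,13,15-hexaene-1,17-diyne, 4 7,9,9-trimethyl-1,4-dioxaspiro[4.5]dec-6-en-8-one
Product: 13 8,8'-[(3E,5E,7E,11E,13E,15E)-3,7,12,16-tetramethyloctadeca-3,5,7,11,13,15-hexaene-1,17-diyne-1,18-diyl]bis(7,9,9-trimethyl-1,4-dioxaspiro[4.5]dec-6-en-8-ol), via dilithium bis-acetylide 12 (not isolated)
Conditions: n-BuLi (2.05 equiv), THF, −78 °C; then 4 (2.2 equiv; two molecules are incorporated, one at each acetylide terminus), −78 → 0 °C; H2O quench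
Reagents that add atoms: ketoisophorone 4-ethylene ketal 4 (second equivalent), CC1=CC2(OCCO2)CC(C)(C)C1=O
Why: 1,2-Addition of a lithium acetylide to the hindered ring ketone (the small sp nucleophile that is known to add to this carbonyl of the ketal) at both chain ends forms the two C6–C7 bonds, the new carbinol centres arising as a mixture that converges in step 9.

Step 8
Reactants: 13 8,8'-[(3E,5E,7E,11E,13E,15E)-3,7,12,16-tetramethyloctadeca-3,5,7,11,13,15-hexaene-1,17-diyne-1,18-diyl]bis(7,9,9-trimethyl-1,4-dioxaspiro[4.5]dec-6-en-8-ol)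
Product: 14 8,8'-[(1E,3E,5E,7E,11E,13E,15E,17E)-3,7,12,16-tetramethyloctadeca-1,3,5,7,11,13,15,17-octaene-1,18-diyl]bis(7,9,9-trimethyl-1,4-dioxaspiro[4.5]dec-6-en-8-ol)
Conditions: Red-Al (NaAlH2(OCH2CH2OCH3)2, 6 equiv), THF, 0 → 25 °C; aq. NaOH work-up
Reagents that add atoms: none
Why: Alkoxide-directed trans-hydroalumination of the two propargylic alcohols (Red-Al reduction) gives the (E)-allylic alcohols and leaves the ketals and the other C=C bonds untouched.

Step 9
Reactants: 14 8,8'-[(1E,3E,5E,7E,11E,13E,15E,17E)-3,7,12,16-tetramethyloctadeca-1,3,5,7,11,13,15,17-octaene-1,18-diyl]bis(7,9,9-trimethyl-1,4-dioxaspiro[4.5]dec-6-en-8-ol)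
Product: 16 (6E,6'E)-rhodoxanthin, via rhodoxanthin bis(ethylene ketal) 15 (not isolated)
Conditions: pTsOH·H2O (0.2 equiv), CH2Cl2, −20 → 0 °C, dark; then THF–H2O (5:1), 25 °C; then reflux in EtOAc–heptane and crystallise
Reagents that add atoms: water, O
Why: Acid ionises each tertiary, polyene-stabilised C6–OH to a delocalised cation whose only β-hydrogens sit on the central CH2–CH2 unit, so E1 loss of a proton there (a 1,10-dehydration of the retro-ionylidene type, the allylic rearrangement–dehydration of classical polyene synthesis) moves every double bond into the retro positions at both ends, the same acid hydrolyses the dioxolanes once water is added, and thermal equilibration with crystallisation is relied on to deliver the all-trans isomer with the chain cis to the CMe2 carbon at both rings.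

Step 10
Reactants: 16 (6E,6'E)-rhodoxanthin
Product: 17 (3S,3'S)-eschscholtzxanthin
Conditions: (R)-Me-CBS oxazaborolidine (0.5 equiv), catecholborane (4 equiv), CH2Cl2–toluene, −78 → −30 °C, dark; MeOH then aq. NaOH work-up
Reagents that add atoms: none
Why: Corey–Bakshi–Shibata reduction, in which catalyst-controlled 1,2-hydride delivery to each enone carbonyl, with the alkenyl (polyene) side as the large group and the CH2–CMe2 side as the small one, should give the (S) carbinol at C3 and C3' with the (R) catalyst, the ee of the final target being equal to the selectivity per carbonyl.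

Step 11
Reactants: 17 (3S,3'S)-eschscholtzxanthin
Product: 19 anhydroeschscholtzxanthin (target; carbinol carbon S), via eschscholtzxanthin mono-sulfamate 18 (not isolated)
Conditions: Burgess reagent (0.9 equiv), THF–benzene, 0 → 25 °C, dark; chromatography on base-washed silica
Reagents that add atoms: none
Why: Burgess dehydration, in which the sulfamate ester of one secondary allylic alcohol eliminates by a syn pathway toward C2 (the only carbon next to C3 that carries hydrogen) to give the conjugated ring triene under non-acidic conditions that spare the acid-sensitive gem-dimethyl triene ring, the reagent being limiting so that the mono-dehydrated product dominates (statistical, about 45%, diol 17 recovered and recycled) and the untouched carbinol keeps its (S) configuration.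

**Compound list**
1 | 2-methylcyclopent-2-en-1-one | CC1=CCCC1=O | starting material
2 | 2,6,6-trimethylcyclohex-2-en-1-one | CC1=CCCC(C)(C)C1=O | intermediate
3 | 2,6,6-trimethylcyclohex-2-ene-1,4-dione (ketoisophorone) | CC1=CC(=O)CC(C)(C)C1=O | intermediate
4 | 7,9,9-trimethyl-1,4-dioxaspiro[4.5]dec-6-en-8-one (ketoisophorone 4-ethylene ketal) | CC1=CC2(OCCO2)CC(C)(C)C1=O | intermediate
5 | hexa-1,5-diene | C=CCCC=C | starting material
6 | methacrolein (2-methylprop-2-enal) | CC(=C)C=O | starting material
7 | (2E,6E)-2,7-dimethylocta-2,6-dienedial | O=C/C(C)=C/CC/C=C(C)/C=O | intermediate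
8 | (2E)-3-methylpent-2-en-4-yn-1-ol | C#C/C(C)=C/CO | starting material
9 | [(2E)-3-methylpent-2-en-4-yn-1-yl]triphenylphosphonium bromide | C#C/C(C)=C/C[P+](c1ccccc1)(c1ccccc1)c1ccccc1.[Br-] | intermediate
10 | enynyl phosphorus ylide, [(2E)-3-methylpent-2-en-4-yn-1-ylidene]triphenylphosphorane (not isolated) | C#C/C(C)=C/C=P(c1ccccc1)(c1ccccc1)c1ccccc1 | intermediate
11 | (3E,5E,7E,11E,13E,15E)-3,7,12,16-tetramethyloctadeca-3,5,7,11,13,15-hexaene-1,17-diyne (drawn all-E) | C#C/C(C)=C/C=C/C(C)=C/CC/C=C(C)/C=C/C=C(C)/C#C | intermediate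
12 | dilithium bis-acetylide of 11 (not isolated) | [Li]C#C/C(C)=C/C=C/C(C)=C/CC/C=C(C)/C=C/C=C(C)/C#C[Li] | intermediate
13 | 8,8'-[(3E,5E,7E,11E,13E,15E)-3,7,12,16-tetramethyloctadeca-3,5,7,11,13,15-hexaene-1,17-diyne-1,18-diyl]bis(7,9,9-trimethyl-1,4-dioxaspiro[4.5]dec-6-en-8-ol) (carbinol diastereomers) | CC1=CC2(OCCO2)CC(C)(C)C1(O)C#C/C(C)=C/C=C/C(C)=C/CC/C=C(C)/C=C/C=C(C)/C#CC1(O)C(C)=CC2(OCCO2)CC1(C)C | intermediate
14 | 8,8'-[(1E,3E,5E,7E,11E,13E,15E,17E)-3,7,12,16-tetramethyloctadeca-1,3,5,7,11,13,15,17-octaene-1,18-diyl]bis(7,9,9-trimethyl-1,4-dioxaspiro[4.5]dec-6-en-8-ol) (carbinol diastereomers) | CC1=CC2(OCCO2)CC(C)(C)C1(O)/C=C/C(C)=C/C=C/C(C)=C/CC/C=C(C)/C=C/C=C(C)/C=C/C1(O)C(C)=CC2(OCCO2)CC1(C)C | intermediate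
15 | rhodoxanthin bis(ethylene ketal), all-trans retro-polyene with both C3 carbonyls as dioxolanes (not isolated) | CC1=CC2(OCCO2)CC(C)(C)\C1=C/C=C(C)/C=C/C=C(C)/C=C/C=C/C(C)=C/C=C/C(C)=C/C=C1/C(C)=CC2(OCCO2)CC1(C)C | intermediate
16 | (6E,6'E)-rhodoxanthin (4',5'-didehydro-4,5'-retro-β,β-carotene-3,3'-dione, all-trans, chain cis to CMe2 at both rings) | CC1=CC(=O)CC(C)(C)\C1=C/C=C(C)/C=C/C=C(C)/C=C/C=C/C(C)=C/C=C/C(C)=C/C=C1/C(C)=CC(=O)CC1(C)C | intermediate
17 | (3S,3'S)-eschscholtzxanthin (4',5'-didehydro-4,5'-retro-β,β-carotene-3,3'-diol, all-trans) | CC1=C[C@@H](O)CC(C)(C)\C1=C/C=C(C)/C=C/C=C(C)/C=C/C=C/C(C)=C/C=C/C(C)=C/C=C1/C(C)=C[C@@H](O)CC1(C)C | intermediate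
18 | eschscholtzxanthin mono-sulfamate, triethylammonium salt of the 3-O-[N-(methoxycarbonyl)sulfamoyl] derivative of 17 (not isolated) | CC1=C[C@@H](OS(=O)(=O)[N-]C(=O)OC)CC(C)(C)\C1=C/C=C(C)/C=C/C=C(C)/C=C/C=C/C(C)=C/C=C/C(C)=C/C=C1/C(C)=C[C@@H](O)CC1(C)C.CC[NH+](CC)CC | intermediate
19 | anhydroeschscholtzxanthin (CNP0202479.1): all-trans retro-carotenoid with a 2,6,6-trimethylcyclohexa-2,4-dien-1-ylidene end and a (4S)-4-hydroxy-2,6,6-trimethylcyclohex-2-en-1-ylidene end, chain cis to CMe2 at both rings | CC1=CC=CC(C)(C)\C1=C/C=C(C)/C=C/C=C(C)/C=C/C=C/C(C)=C/C=C/C(C)=C/C=C1/C(C)=C[C@@H](O)CC1(C)C | target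

**Step count.** Total steps: 11. Longest linear sequence: 8 steps (1, 2, 3, 7, 8, 9, 10, 11).

**Three steps most likely to fail**

Step 1 (the proposed new ring expansion; main risk is dipolar addition of 2-diazopropane to the C=C bond, or migration of the vinyl carbon). The fallback uses known chemistry and builds the quaternary carbon one carbon at a time. It sets out from 1: BF3·OEt2-promoted one-carbon ring expansion with trimethylsilyldiazomethane (CH2Cl2, −78 °C, sp3 carbon migrating) gives 2-methyl-6-(trimethylsilyl)cyclohex-2-en-1-one F1. Protodesilylation (K2CO3, MeOH) gives 2-methylcyclohex-2-en-1-one F2. Kinetic α'-enolate methylation (LDA, MeI, THF, −78 °C) gives 2,6-dimethylcyclohex-2-en-1-one F3, and a second LDA/MeI methylation comes back to the route at 2.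

Step 10 (CBS reduction of a long polyene-conjugated dione; the enantioselectivity is untested here and a (3R,3'S) by-product cannot be removed easily). The fallback sets the stereocentre early on the ring. It sets out from 3: asymmetric transfer hydrogenation of the unhindered C4 ketone (RuCl(p-cymene)(TsDPEN), ligand enantiomer chosen for the 4S alcohol, HCO2H–Et3N) gives (4S)-4-hydroxy-2,6,6-trimethylcyclohex-2-en-1-one F4. Silylation (TBSCl, imidazole) gives (4S)-4-(tert-butyldimethylsilyloxy)-2,6,6-trimethylcyclohex-2-en-1-one F5. Addition of 12 to two equivalents of F5 gives the bis-silyl diyne diol F6, and Red-Al reduction gives the bis-silyl octaene diol F7. Mild acid-catalysed double 1,10-dehydration (pyridinium p-toluenesulfonate, CH2Cl2, 0 °C) gives eschscholtzxanthin bis(tert-butyldimethylsilyl) ether F8, and TBAF comes back to the route at 17. In this variant proton loss from C3–H could compete with loss from the central CH2–CH2 in the dehydration, which is why it is not the main route.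

Step 11 (statistical mono-dehydration; over-dehydration and loss of material through the sensitive polyenylic cation). The fallback desymmetrises with a protecting group so that the elimination itself can be driven to completion. It sets out from 17: TBSCl (1.0 equiv) and imidazole give eschscholtzxanthin mono(tert-butyldimethylsilyl) ether F9, with the diol and the bis-ether separated and recycled. Burgess reagent in excess (or Martin sulfurane) gives anhydroeschscholtzxanthin tert-butyldimethylsilyl ether F10, and TBAF (THF, 0 °C) comes back to the route at 19.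

**Further compounds**
F1 | step 1 | 2-methyl-6-(trimethylsilyl)cyclohex-2-en-1-one | CC1=CCCC([Si](C)(C)C)C1=O
F2 | step 1 | 2-methylcyclohex-2-en-1-one | CC1=CCCCC1=O
F3 | step 1 | 2,6-dimethylcyclohex-2-en-1-one | CC1=CCCC(C)C1=O
F4 | step 10 | (4S)-4-hydroxy-2,6,6-trimethylcyclohex-2-en-1-one | CC1=C[C@@H](O)CC(C)(C)C1=O
F5 | step 10 | (4S)-4-(tert-butyldimethylsilyloxy)-2,6,6-trimethylcyclohex-2-en-1-one | CC1=C[C@@H](O[Si](C)(C)C(C)(C)C)CC(C)(C)C1=O
F6 | step 10 | 1,1'-[(3E,5E,7E,11E,13E,15E)-3,7,12,16-tetramethyloctadeca-3,5,7,11,13,15-hexaene-1,17-diyne-1,18-diyl]bis[(4S)-4-(tert-butyldimethylsilyloxy)-2,6,6-trimethylcyclohex-2-en-1-ol] | CC1=C[C@@H](O[Si](C)(C)C(C)(C)C)CC(C)(C)C1(O)C#C/C(C)=C/C=C/C(C)=C/CC/C=C(C)/C=C/C=C(C)/C#CC1(O)C(C)=C[C@@H](O[Si](C)(C)C(C)(C)C)CC1(C)C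
F7 | step 10 | 1,1'-[(1E,3E,5E,7E,11E,13E,15E,17E)-3,7,12,16-tetramethyloctadeca-1,3,5,7,11,13,15,17-octaene-1,18-diyl]bis[(4S)-4-(tert-butyldimethylsilyloxy)-2,6,6-trimethylcyclohex-2-en-1-ol] | CC1=C[C@@H](O[Si](C)(C)C(C)(C)C)CC(C)(C)C1(O)/C=C/C(C)=C/C=C/C(C)=C/CC/C=C(C)/C=C/C=C(C)/C=C/C1(O)C(C)=C[C@@H](O[Si](C)(C)C(C)(C)C)CC1(C)C
F8 | step 10 | (3S,3'S)-eschscholtzxanthin bis(tert-butyldimethylsilyl) ether | CC1=C[C@@H](O[Si](C)(C)C(C)(C)C)CC(C)(C)\C1=C/C=C(C)/C=C/C=C(C)/C=C/C=C/C(C)=C/C=C/C(C)=C/C=C1/C(C)=C[C@@H](O[Si](C)(C)C(C)(C)C)CC1(C)C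
F9 | step 11 | (3S,3'S)-eschscholtzxanthin mono(tert-butyldimethylsilyl) ether | CC1=C[C@@H](O)CC(C)(C)\C1=C/C=C(C)/C=C/C=C(C)/C=C/C=C/C(C)=C/C=C/C(C)=C/C=C1/C(C)=C[C@@H](O[Si](C)(C)C(C)(C)C)CC1(C)C
F10 | step 11 | anhydroeschscholtzxanthin tert-butyldimethylsilyl ether | CC1=CC=CC(C)(C)\C1=C/C=C(C)/C=C/C=C(C)/C=C/C=C/C(C)=C/C=C/C(C)=C/C=C1/C(C)=C[C@@H](O[Si](C)(C)C(C)(C)C)CC1(C)C
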